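**Plan**

1. Target: 2-(6-bromo-1H-indol-3-yl)-4-(1H-indol-3-yl)-1H-imidazole. Remark: it has no stereocentre, so the single-enantiomer request is met trivially and the route is planned for the achiral structure as drawn (Ts = 4-methylbenzenesulfonyl, PMB = 4-methoxybenzyl).
2. Enabling feature: in the imidazole ring, C5 is a bare CH next to N1, C4 carries an indol-3-yl group, and C2 sits at the carboxylic acid oxidation level between both nitrogens. This is the pattern delivered by an N-acylglycine-derived oxazolium-5-olate (C5–N1–C2) and an aldimine (C4–N3).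
3. Retrosynthesis: the three N–H bonds are unmasked last (two Ts, one PMB). The imidazole is cut at C4–C5 and C2–N3 into an N-acyl-N-PMB-glycine and an N-tosyl aldimine. The glycine piece is cut at the amide C–N and benzylic N–C bonds, and the imine at C=N.
4. Forward: both indole rings are bought intact. 6-Bromoindole is formylated at C3, N-tosylated, oxidised to the acid and coupled to PMB-glycinate; indole-3-carbaldehyde is tosylated and condensed to the sulfonylimine. The imidazole is the only ring formed (step 9) and joins the two halves, after which PMB and both Ts groups are removed.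
5. Stereochemistry: nothing to set. The only stereo element on the way is the thermodynamic E geometry of the sulfonylimine, which is erased in step 9.

Key step: step 9

**Route**

Step 1
Reactants: 1 6-bromoindole
Product: 3 6-bromo-1H-indole-3-carbaldehyde, via iminium chloride 2 (not isolated)
Conditions: POCl3, DMF, 0 → 40 °C; then aq. NaOH, 90 °C
Reagents that add atoms: N,N-dimethylformamide, CN(C)C=O; water, O
Why: Vilsmeier–Haack formylation, in which the electron-rich indole C3 attacks the chloroiminium ion and the resulting iminium salt 2 is hydrolysed by aqueous base, the aryl bromide being inert.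

Step 2
Reactants: 3 6-bromo-1H-indole-3-carbaldehyde
Product: 4 6-bromo-1-tosyl-1H-indole-3-carbaldehyde
Conditions: NaH, TsCl, THF, 0 °C → rt
Reagents that add atoms: p-toluenesulfonyl chloride, Cc1ccc(cc1)S(Cl)(=O)=O
Why: N-sulfonylation of the indolyl anion (the 3-formyl group acidifies N–H), which also deactivates the indole for the oxidation and acid steps that follow.

Step 3
Reactants: 4 6-bromo-1-tosyl-1H-indole-3-carbaldehyde
Product: 5 6-bromo-1-tosyl-1H-indole-3-carboxylic acid
Conditions: NaClO2, NaH2PO4, 2-methyl-2-butene, t-BuOH/THF/H2O, rt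
Reagents that add atoms: sodium chlorite, [Na+].[O-]Cl=O
Why: Pinnick oxidation of an aromatic aldehyde, with the alkene scavenging hypochlorous acid so that the sulfonyl-deactivated indole should not be chlorinated.

Step 4
Reactants: 6 tert-butyl glycinate; 7 4-methoxybenzaldehyde
Product: 9 tert-butyl N-(4-methoxybenzyl)glycinate, via N-benzylidene glycinate 8 (not isolated)
Conditions: MeOH, rt; then NaBH4, 0 °C
Reagents that add atoms: none
Why: Stepwise reductive amination (imine condensation, then borohydride reduction) should avoid dialkylation and leave the tert-butyl ester untouched.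

Step 5
Reactants: 5 6-bromo-1-tosyl-1H-indole-3-carboxylic acid; 9 tert-butyl N-(4-methoxybenzyl)glycinate
Product: 11 tert-butyl N-(6-bromo-1-tosyl-1H-indole-3-carbonyl)-N-(4-methoxybenzyl)glycinate, via acid chloride 10 (not isolated)
Conditions: (COCl)2, cat. DMF, CH2Cl2, 0 °C → rt, evaporate; then 9, Et3N, CH2Cl2, 0 °C → rt
Reagents that add atoms: none
Why: Acid chloride formation followed by N-acylation of the secondary amine, the acid chloride being reactive enough for the hindered N-benzyl glycinate.

Step 6
Reactants: 11 tert-butyl N-(6-bromo-1-tosyl-1H-indole-3-carbonyl)-N-(4-methoxybenzyl)glycinate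
Product: 12 N-(6-bromo-1-tosyl-1H-indole-3-carbonyl)-N-(4-methoxybenzyl)glycine
Conditions: TFA/CH2Cl2 (1:2), rt
Reagents that add atoms: none
Why: Acidolysis of the tert-butyl ester (E1 loss of isobutene) at room temperature, where the N-PMB amide, both sulfonamide-type N–Ts bonds and the aryl bromide are stable; it avoids a hydroxide saponification that would endanger the N-tosylindole.

Step 7
Reactants: 13 indole-3-carbaldehyde
Product: 14 1-tosyl-1H-indole-3-carbaldehyde
Conditions: NaH, TsCl, THF, 0 °C → rt
Reagents that add atoms: p-toluenesulfonyl chloride, Cc1ccc(cc1)S(Cl)(=O)=O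
Why: N-sulfonylation of the indolyl anion, which removes the vinylogous-amide deactivation of the aldehyde and makes the derived imine electrophilic.

Step 8
Reactants: 14 1-tosyl-1H-indole-3-carbaldehyde
Product: 15 (E)-4-methyl-N-[(1-tosyl-1H-indol-3-yl)methylene]benzenesulfonamide
Conditions: TsNH2, TiCl4 (0.5 equiv), Et3N, CH2Cl2, 0 °C → rt; filtration and crystallisation, no silica
Reagents that add atoms: p-toluenesulfonamide, Cc1ccc(cc1)S(N)(=O)=O
Why: Titanium-mediated dehydrative condensation of a sulfonamide with an aromatic aldehyde, which should give the N-sulfonyl aldimine as the thermodynamically favoured E isomer.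

Step 9
Reactants: 12 N-(6-bromo-1-tosyl-1H-indole-3-carbonyl)-N-(4-methoxybenzyl)glycine; 15 (E)-4-methyl-N-[(1-tosyl-1H-indol-3-yl)methylene]benzenesulfonamide
Product: 19 2-(6-bromo-1-tosyl-1H-indol-3-yl)-1-(4-methoxybenzyl)-4-(1-tosyl-1H-indol-3-yl)-1H-imidazole, via münchnone 16 (not isolated), via bicyclic cycloadduct 17 (not isolated), via decarboxylated azomethine ylide 18 (not isolated)
Conditions: EDC (free base, 2 equiv, added slowly), 15 (1.5 equiv), CH2Cl2, rt → 40 °C
Reagents that add atoms: none
Why: Carbodiimide activation of the carboxyl group lets the amide oxygen close to the 5-oxo-oxazolium ion, which loses its acidic C4 proton to give münchnone 16, a cyclic azomethine ylide with termini at C2 and C4. The dipole should add across the C=N bond of 15 in a Huisgen-type 1,3-dipolar cycloaddition to give bicycle 17, which extrudes CO2 by cycloreversion to ylide 18; expulsion of p-toluenesulfinate from N3 and loss of the C4 proton then aromatise the ring to 19. The closest known reaction type is the imidazole synthesis from münchnones and N-sulfonyl aldimines, including carbodiimide-generated dipoles from N-acyl-N-benzylglycines with aryl and heteroaryl sulfonylimines. The imidazole is closed by an intermolecular two-bond annulation that forms C4–C5 and C2–N3 in one cycloaddition event (or a fast Mannich addition and ring closure), so no Baldwin-restricted cyclisation is involved. No stereocentre survives, because the three sp3 centres of 17 are transient and are erased on aromatisation. The step needs the regiochemistry in which the glycine-derived carbon of the dipole bonds to the imine carbon, which is secured by that carbon being the unsubstituted, enolate-like nucleophilic terminus and the sulfonylimine carbon the electrophilic partner; slow carbodiimide addition in the presence of excess 15 keeps the dipole concentration low so that capture should outrun its self-acylation.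

Step 10
Reactants: 19 2-(6-bromo-1-tosyl-1H-indol-3-yl)-1-(4-methoxybenzyl)-4-(1-tosyl-1H-indol-3-yl)-1H-imidazole
Product: 20 2-(6-bromo-1-tosyl-1H-indol-3-yl)-4-(1-tosyl-1H-indol-3-yl)-1H-imidazole
Conditions: TFA, anisole, 70 °C
Reagents that add atoms: none
Why: Acidolytic SN1 cleavage of the benzylic N–C bond of the protonated imidazole, with Friedel–Crafts capture of the 4-methoxybenzyl cation by anisole, while the N-tosyl groups keep both indoles inert to that cation.

Step 11
Reactants: 20 2-(6-bromo-1-tosyl-1H-indol-3-yl)-4-(1-tosyl-1H-indol-3-yl)-1H-imidazole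
Product: 21 nortopsentin B, 2-(6-bromo-1H-indol-3-yl)-4-(1H-indol-3-yl)-1H-imidazole
Conditions: NaOH (aq.), MeOH/THF, 65 °C
Reagents that add atoms: none
Why: Nucleophilic cleavage of the N–S bonds of the N-sulfonylindoles by hydroxide/methoxide (the indolyl anion is a good leaving group), under which the aryl bromide and the imidazole are stable.

**Compound list**

1 | 6-bromoindole | Brc1ccc2cc[nH]c2c1 | starting material
2 | (6-bromo-1H-indol-3-yl)methylene-dimethyliminium chloride | C[N+](C)=Cc1c[nH]c2cc(Br)ccc12.[Cl-] | intermediate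
3 | 6-bromo-1H-indole-3-carbaldehyde | O=Cc1c[nH]c2cc(Br)ccc12 | intermediate
4 | 6-bromo-1-tosyl-1H-indole-3-carbaldehyde | O=Cc1cn(S(=O)(=O)c2ccc(C)cc2)c2cc(Br)ccc12 | intermediate
5 | 6-bromo-1-tosyl-1H-indole-3-carboxylic acid | OC(=O)c1cn(S(=O)(=O)c2ccc(C)cc2)c2cc(Br)ccc12 | intermediate
6 | tert-butyl glycinate | CC(C)(C)OC(=O)CN | starting material
7 | 4-methoxybenzaldehyde | COc1ccc(C=O)cc1 | starting material
8 | tert-butyl (E)-N-(4-methoxybenzylidene)glycinate | COc1ccc(/C=N/CC(=O)OC(C)(C)C)cc1 | intermediate
9 | tert-butyl N-(4-methoxybenzyl)glycinate | COc1ccc(CNCC(=O)OC(C)(C)C)cc1 | intermediate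
10 | 6-bromo-1-tosyl-1H-indole-3-carbonyl chloride | ClC(=O)c1cn(S(=O)(=O)c2ccc(C)cc2)c2cc(Br)ccc12 | intermediate
11 | tert-butyl N-(6-bromo-1-tosyl-1H-indole-3-carbonyl)-N-(4-methoxybenzyl)glycinate | CC(C)(C)OC(=O)CN(Cc1ccc(OC)cc1)C(=O)c1cn(S(=O)(=O)c2ccc(C)cc2)c2cc(Br)ccc12 | intermediate
12 | N-(6-bromo-1-tosyl-1H-indole-3-carbonyl)-N-(4-methoxybenzyl)glycine | OC(=O)CN(Cc1ccc(OC)cc1)C(=O)c1cn(S(=O)(=O)c2ccc(C)cc2)c2cc(Br)ccc12 | intermediate
13 | indole-3-carbaldehyde | O=Cc1c[nH]c2ccccc12 | starting material
14 | 1-tosyl-1H-indole-3-carbaldehyde | O=Cc1cn(S(=O)(=O)c2ccc(C)cc2)c2ccccc12 | intermediate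
15 | (E)-4-methyl-N-[(1-tosyl-1H-indol-3-yl)methylene]benzenesulfonamide | Cc1ccc(cc1)S(=O)(=O)/N=C/c1cn(S(=O)(=O)c2ccc(C)cc2)c2ccccc12 | intermediate
16 | 2-(6-bromo-1-tosyl-1H-indol-3-yl)-3-(4-methoxybenzyl)-1,3-oxazol-3-ium-5-olate (münchnone) | [O-]c1c[n+](Cc2ccc(OC)cc2)c(o1)-c1cn(S(=O)(=O)c2ccc(C)cc2)c2cc(Br)ccc12 | intermediate
17 | 1-(6-bromo-1-tosyl-1H-indol-3-yl)-7-(4-methoxybenzyl)-6-tosyl-5-(1-tosyl-1H-indol-3-yl)-2-oxa-6,7-diazabicyclo[2.2.1]heptan-3-one (racemic, transient, relative configuration not defined) | O=C1OC2(c3cn(S(=O)(=O)c4ccc(C)cc4)c4cc(Br)ccc34)N(Cc3ccc(OC)cc3)C1C(c1cn(S(=O)(=O)c3ccc(C)cc3)c3ccccc13)N2S(=O)(=O)c1ccc(C)cc1 | intermediate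
18 | 2-(6-bromo-1-tosyl-1H-indol-3-yl)-1-(4-methoxybenzyl)-3-tosyl-4-(1-tosyl-1H-indol-3-yl)-3,4-dihydroimidazol-1-ium-5-ide (racemic, transient azomethine ylide) | [CH-]1[N+](Cc2ccc(OC)cc2)=C(c2cn(S(=O)(=O)c3ccc(C)cc3)c3cc(Br)ccc23)N(S(=O)(=O)c2ccc(C)cc2)C1c1cn(S(=O)(=O)c2ccc(C)cc2)c2ccccc12 | intermediate
19 | 2-(6-bromo-1-tosyl-1H-indol-3-yl)-1-(4-methoxybenzyl)-4-(1-tosyl-1H-indol-3-yl)-1H-imidazole | COc1ccc(Cn2cc(nc2-c2cn(S(=O)(=O)c3ccc(C)cc3)c3cc(Br)ccc23)-c2cn(S(=O)(=O)c3ccc(C)cc3)c3ccccc23)cc1 | intermediate
20 | 2-(6-bromo-1-tosyl-1H-indol-3-yl)-4-(1-tosyl-1H-indol-3-yl)-1H-imidazole | c1(-c2cn(S(=O)(=O)c3ccc(C)cc3)c3cc(Br)ccc23)nc(c[nH]1)-c1cn(S(=O)(=O)c2ccc(C)cc2)c2ccccc12 | intermediate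
21 | nortopsentin B | Brc1ccc2c(-c3nc(-c4c[nH]c5ccccc45)c[nH]3)c[nH]c2c1 | target

**Step count**

Total: 11 steps. Longest linear sequence: 8 steps (1, 2, 3, 5, 6, 9, 10, 11).

**Steps most likely to fail**

Step 9. The C4-unsubstituted mesoionic dipole may acylate itself faster than it is captured by the imine, or the sulfonylimine may be hydrolysed by adventitious water, so that little imidazole forms. The fallback is a Debus–Radziszewski imidazole synthesis that sets out from aldehyde 4, with commercial 3-acetylindole as the second component. 3-Acetylindole would be N-tosylated (NaH, TsCl, THF) to 3-acetyl-1-tosyl-1H-indole F1. Riley oxidation (SeO2, dioxane/H2O, reflux) should convert it into 2-oxo-2-(1-tosyl-1H-indol-3-yl)acetaldehyde F2. Condensation of F2 with 4 and ammonium acetate in AcOH/MeOH should place the aldehyde carbon of 4 at C2 and the glyoxal carbons at C4 and C5. This path comes back to the route at 20 and bypasses 19 and step 10.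

Step 8. Condensation may stall, or the moisture-sensitive sulfonylimine may revert to aldehyde during isolation. The fallback sets out from 14. Three-component condensation with TsNH2 and sodium p-toluenesulfinate in HCO2H/H2O should give the crystalline, storable α-amido sulfone 4-methyl-N-[(1-tosyl-1H-indol-3-yl)(tosyl)methyl]benzenesulfonamide F3. Shaking it with aqueous NaHCO3/CH2Cl2 just before use eliminates sulfinate and comes back to the route at 15.

Step 10. Heterolysis of the benzylic N–C bond of the protonated imidazole may be sluggish, and prolonged heating in acid may erode the sulfonyl groups. The fallback replaces acid solvolysis by oxidative debenzylation. It sets out from 19, which would be treated with ceric ammonium nitrate in MeCN/H2O at 0 °C → rt. Single-electron oxidation of the anisyl ring and collapse of the benzylic hemiaminal should release 4-methoxybenzaldehyde, and the tosyl-deactivated indoles are expected to withstand the oxidant. The path comes back to the route at 20, and no new compound arises on it (none, F0).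

**Further compounds**

F1 | step 9 | 3-acetyl-1-tosyl-1H-indole | CC(=O)c1cn(S(=O)(=O)c2ccc(C)cc2)c2ccccc12
F2 | step 9 | 2-oxo-2-(1-tosyl-1H-indol-3-yl)acetaldehyde | O=CC(=O)c1cn(S(=O)(=O)c2ccc(C)cc2)c2ccccc12
F3 | step 8 | 4-methyl-N-[(1-tosyl-1H-indol-3-yl)(tosyl)methyl]benzenesulfonamide (racemic) | Cc1ccc(cc1)S(=O)(=O)NC(c1cn(S(=O)(=O)c2ccc(C)cc2)c2ccccc12)S(=O)(=O)c1ccc(C)cc1
F0 | step 10 | none | none
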